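**Retrosynthetic overview**

1. Target 10 comes from pentaol 9 by O-sulfation of its only aliphatic hydroxyl; 9 comes from tribromide 7 by cleavage of the two aryl methyl ethers and of the chain acetate.
2. Tribromide 7 comes from the bromine-free bis-guaiacol 4 by one threefold electrophilic bromination. The strategy rests on where the bromines sit: on C5 of ring A (the ring with the ethyl chain on C1, between the C4 oxygen and the benzyl-bearing C6) and on C5' and C6' of ring B (beside the C4' oxygen and on the next carbon). A free C4/C4' phenol with a C3/C3' methyl ether activates exactly these carbons, whereas the unbrominated C2 and C2' lie ortho only to the methoxy oxygen.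
3. Bis-guaiacol 4 comes from homovanillyl acetate 2 and vanillyl alcohol 3 by acid-catalysed benzylation, forming the C6–CH2 bond para to the C3 methoxy group; 2 comes from homovanillyl alcohol 1.
4. No ring is formed: rings A and B are bought as 1 and 3, and the target has no stereocentre.

Key step: step 3

Assumption: the target is taken as drawn, the free alkyl hydrogen sulfate; this strong acid should be kept cold and freeze-dried from dilute solution (neutralisation with KHCO3 would give the potassium salt).

**Route**

Step 1
Reactants: 1 homovanillyl alcohol, 2-(4-hydroxy-3-methoxyphenyl)ethanol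
Product: 2 homovanillyl acetate, 2-(4-hydroxy-3-methoxyphenyl)ethyl acetate
Conditions: vinyl acetate (3 equiv), immobilised Candida antarctica lipase B, t-BuOMe, 40 °C
Reagents that add atoms: vinyl acetate, CC(=O)OC=C
Why: Lipase-catalysed transesterification with an enol ester acylates only the primary aliphatic hydroxyl, because the phenol is not accepted by the enzyme and the vinyl alcohol released tautomerises to acetaldehyde, which makes the acyl transfer irreversible.

Step 2
Reactants: 2 homovanillyl acetate (3 equiv); 3 vanillyl alcohol, 4-(hydroxymethyl)-2-methoxyphenol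
Product: 4 2-[4-hydroxy-2-(4-hydroxy-3-methoxybenzyl)-5-methoxyphenyl]ethyl acetate
Conditions: p-TsOH·H2O (10 mol %), (CF3)2CHOH, 0 °C to rt, slow addition of 3 to 2; excess 2 recovered by chromatography
Reagents that add atoms: none
Why: Friedel–Crafts benzylation: acid in the ionising, non-nucleophilic fluoroalcohol turns the para-hydroxybenzylic alcohol 3 into its benzylic cation (a protonated para-quinone methide) with loss of water, and this cation attacks C6 of 2, the carbon para to the C3 methoxy group and ortho to the alkyl chain, as in acid-catalysed condensation of guaiacyl units, while the excess of 2 and the slow addition of 3 hold back self-condensation of 3 and a second benzylation of 4.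

Step 3
Reactants: 4 2-[4-hydroxy-2-(4-hydroxy-3-methoxybenzyl)-5-methoxyphenyl]ethyl acetate
Product: 7 2-[3-bromo-2-(2,3-dibromo-4-hydroxy-5-methoxybenzyl)-4-hydroxy-5-methoxyphenyl]ethyl acetate, via C5-monobromide 5 (not isolated), via C5,C5'-dibromide 6 (not isolated)
Conditions: KBr (3.05 equiv), NH4VO3 (5 mol %), 30% aq. H2O2 (3.3 equiv, added over 2 h), 0.5 M aq. H2SO4/MeCN 1:1, 0 °C to rt, dark
Reagents that add atoms: potassium bromide, [K+].[Br-]
Why: NH4VO3 and H2O2 form a peroxo complex of pentavalent vanadium that oxidises bromide to an electrophilic bromine species (hypobromous acid or its equivalent), and each C–Br bond then forms by electrophilic aromatic substitution through a Wheland intermediate that loses a proton. The closest known reaction type is the vanadate/peroxide/bromide haloperoxidase-mimic bromination of phenols and anisoles, and the pattern sought matches the known ortho-halogenation of 4-substituted guaiacols and the 5,6-dihalogenation of vanillin- and creosol-type rings. No ring is closed and no stereocentre is created. The selectivity needed is positional: of the five free ring carbons, C5 of ring A (ortho to the free C4–OH and to the benzylic CH2), C5' of ring B (ortho to the free C4'–OH) and C6' of ring B (para to the C3'–OMe and ortho to the CH2) must react, while C2 and C2' must not. This is secured by keeping C4 and C4' as free phenols and C3 and C3' as methyl ethers, so that C2 and C2' are activated only by an ortho methoxy group, are each wedged between that group and a carbon substituent, and sit on rings already deactivated by bromine once the wanted positions have reacted; bromide is the limiting reagent, so a fourth bromination or ipso attack at C1' cannot run on. The two positions ortho to a free hydroxyl (C5 and C5') should react first, in either order, and C6' last, but the product does not depend on that order.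

Step 4
Reactants: 7 2-[3-bromo-2-(2,3-dibromo-4-hydroxy-5-methoxybenzyl)-4-hydroxy-5-methoxyphenyl]ethyl acetate
Product: 8 2-[3-bromo-2-(2,3-dibromo-4,5-dihydroxybenzyl)-4,5-dihydroxyphenyl]ethyl acetate
Conditions: BBr3 (6 equiv), CH2Cl2, −78 °C to 0 °C; then ice/H2O
Reagents that add atoms: none
Why: BBr3 cleavage of aryl methyl ethers: boron binds each methoxy oxygen and bromide removes the methyl group by SN2 attack, which leaves the aryl bromides and the diarylmethane untouched and, at or below 0 °C, should spare the primary acetate.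

Step 5
Reactants: 8 2-[3-bromo-2-(2,3-dibromo-4,5-dihydroxybenzyl)-4,5-dihydroxyphenyl]ethyl acetate
Product: 9 3-bromo-4-(2,3-dibromo-4,5-dihydroxybenzyl)-5-(2-hydroxyethyl)benzene-1,2-diol
Conditions: HCl (1.25 M in MeOH), rt, Ar
Reagents that add atoms: none
Why: Acid-catalysed transesterification (methanolysis) removes the acetate as methyl acetate and is chosen over basic methanolysis because the two bromocatechols stay protonated and are not oxidised to ortho-quinones.

Step 6
Reactants: 9 3-bromo-4-(2,3-dibromo-4,5-dihydroxybenzyl)-5-(2-hydroxyethyl)benzene-1,2-diol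
Product: 10 2-[3-bromo-2-(2,3-dibromo-4,5-dihydroxybenzyl)-4,5-dihydroxyphenyl]ethyl hydrogen sulfate
Conditions: H2SO4 (1.1 equiv), DCC (5 equiv), DMF, 0 °C, Ar; filtration, C18 chromatography (H2O/MeOH), freeze-drying
Reagents that add atoms: sulfuric acid, OS(=O)(=O)O
Why: Carbodiimide-mediated sulfation: DCC activates sulfuric acid as an O-sulfoisourea that passes SO3 to the unhindered primary alcohol, a reaction type known to prefer aliphatic over phenolic hydroxyls under these cold acidic conditions, and here the four phenolic hydroxyls are further shielded by a neighbouring bromine or oxygen, so about one equivalent of acid should give the monosulfate.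

**Compound list**

1 | homovanillyl alcohol, 2-(4-hydroxy-3-methoxyphenyl)ethanol | COc1cc(CCO)ccc1O | starting material
2 | homovanillyl acetate, 2-(4-hydroxy-3-methoxyphenyl)ethyl acetate | CC(=O)OCCc1ccc(O)c(OC)c1 | intermediate
3 | vanillyl alcohol, 4-(hydroxymethyl)-2-methoxyphenol | COc1cc(CO)ccc1O | starting material
4 | 2-[4-hydroxy-2-(4-hydroxy-3-methoxybenzyl)-5-methoxyphenyl]ethyl acetate | CC(=O)OCCc1cc(OC)c(O)cc1Cc1ccc(O)c(OC)c1 | intermediate
5 | 2-[3-bromo-4-hydroxy-2-(4-hydroxy-3-methoxybenzyl)-5-methoxyphenyl]ethyl acetate | CC(=O)OCCc1cc(OC)c(O)c(Br)c1Cc1ccc(O)c(OC)c1 | intermediate (not isolated)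
6 | 2-[3-bromo-2-(3-bromo-4-hydroxy-5-methoxybenzyl)-4-hydroxy-5-methoxyphenyl]ethyl acetate | CC(=O)OCCc1cc(OC)c(O)c(Br)c1Cc1cc(Br)c(O)c(OC)c1 | intermediate (not isolated)
7 | 2-[3-bromo-2-(2,3-dibromo-4-hydroxy-5-methoxybenzyl)-4-hydroxy-5-methoxyphenyl]ethyl acetate | CC(=O)OCCc1cc(OC)c(O)c(Br)c1Cc1cc(OC)c(O)c(Br)c1Br | intermediate
8 | 2-[3-bromo-2-(2,3-dibromo-4,5-dihydroxybenzyl)-4,5-dihydroxyphenyl]ethyl acetate | CC(=O)OCCc1cc(O)c(O)c(Br)c1Cc1cc(O)c(O)c(Br)c1Br | intermediate
9 | 3-bromo-4-(2,3-dibromo-4,5-dihydroxybenzyl)-5-(2-hydroxyethyl)benzene-1,2-diol | OCCc1cc(O)c(O)c(Br)c1Cc1cc(O)c(O)c(Br)c1Br | intermediate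
10 | 2-[3-bromo-2-(2,3-dibromo-4,5-dihydroxybenzyl)-4,5-dihydroxyphenyl]ethyl hydrogen sulfate | O=S(=O)(O)OCCc1cc(O)c(O)c(Br)c1Cc1cc(O)c(O)c(Br)c1Br | target

**Step count and risks**

Total steps: 6. Longest linear sequence: 6 steps (1, 2, 4, 7, 8, 9, 10); 3 is used as bought.

Steps most likely to fail:

1. Step 3. The bromination may not stop cleanly at three sites. A fourth bromine may enter at C2 of ring A. Ipso attack at C1' (para to the C4' hydroxyl) may cleave the diarylmethane or oxidise it through a para-quinone methide. The third bromination may lag and leave mixtures of partly brominated material. The fallback sets out from 2 and brings the two bromines of ring B in with the fragment. Commercial 5-bromovanillin is brominated (Br2, Fe powder, NaOAc, AcOH, warm) to 2,3-dibromo-4-hydroxy-5-methoxybenzaldehyde F1 and reduced (NaBH4, MeOH, 0 °C) to 2,3-dibromo-4-hydroxy-5-methoxybenzyl alcohol F2. Its ring is too deactivated to condense with itself. F2 benzylates 2 at C6 (TfOH 10 mol %, (CF3)2CHOH, rt) to give 2-[2-(2,3-dibromo-4-hydroxy-5-methoxybenzyl)-4-hydroxy-5-methoxyphenyl]ethyl acetate F3. Ring B of F3 has only the deactivated C2' open, so one equivalent of NBS (MeCN, 0 °C) only has to brominate ring A ortho to the C4 hydroxyl, and the route is rejoined at 7.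

2. Step 2. The vanillyl cation may be captured by the ring of 3 or of product 4 (oligomers), and attack at C5 of 2, ortho to the free hydroxyl, may give a regioisomeric diarylmethane that is hard to separate. The fallback sets out from 1 and 3 and masks both phenols so that the methoxy groups alone direct. Ac2O/pyridine gives 2-(4-acetoxy-3-methoxyphenyl)ethyl acetate F4 from 1 and 4-acetoxy-3-methoxybenzyl acetate F5 from 3. Benzylation of F4 (3 equiv) with F5 (FeCl3 10 mol %, MeNO2, 50 °C) should go para to the methoxy group of the less nucleophilic, acetate-blocked ring and give 2-[4-acetoxy-2-(4-acetoxy-3-methoxybenzyl)-5-methoxyphenyl]ethyl acetate F6. Pyrrolidine (MeCN, 0 °C) then removes the two aryl acetates by aminolysis and leaves the alkyl acetate, and the route is rejoined at 4.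

3. Step 6. Sulfation may not stay at the primary alcohol (competing O-sulfation of the catechol hydroxyls), and the free hydrogen sulfate may hydrolyse itself during concentration. The fallback sets out from 8 and blocks the phenols. TBSCl/imidazole (DMF, rt) gives 2-[3-bromo-4,5-bis(tert-butyldimethylsilyloxy)-2-[2,3-dibromo-4,5-bis(tert-butyldimethylsilyloxy)benzyl]phenyl]ethyl acetate F7. Reduction with i-Bu2AlH (CH2Cl2, −78 °C) removes the acetate and gives the tetrasilylated primary alcohol F8. SO3·pyridine (pyridine, rt) gives the pyridinium salt of the tetrasilylated alkyl sulfate F9. Bu4NF buffered with AcOH (THF, 0 °C), followed by a sulfonic acid resin in its acid form, removes the four silyl groups and the counter-ion, and the route is rejoined at 10.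

**Further compounds**

F1 | step 3 | 2,3-dibromo-4-hydroxy-5-methoxybenzaldehyde | O=Cc1cc(OC)c(O)c(Br)c1Br
F2 | step 3 | 2,3-dibromo-4-hydroxy-5-methoxybenzyl alcohol | OCc1cc(OC)c(O)c(Br)c1Br
F3 | step 3 | 2-[2-(2,3-dibromo-4-hydroxy-5-methoxybenzyl)-4-hydroxy-5-methoxyphenyl]ethyl acetate | CC(=O)OCCc1cc(OC)c(O)cc1Cc1cc(OC)c(O)c(Br)c1Br
F4 | step 2 | 2-(4-acetoxy-3-methoxyphenyl)ethyl acetate | CC(=O)OCCc1ccc(OC(C)=O)c(OC)c1
F5 | step 2 | 4-acetoxy-3-methoxybenzyl acetate | CC(=O)OCc1ccc(OC(C)=O)c(OC)c1
F6 | step 2 | 2-[4-acetoxy-2-(4-acetoxy-3-methoxybenzyl)-5-methoxyphenyl]ethyl acetate | CC(=O)OCCc1cc(OC)c(OC(C)=O)cc1Cc1ccc(OC(C)=O)c(OC)c1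
F7 | step 6 | 2-[3-bromo-4,5-bis(tert-butyldimethylsilyloxy)-2-[2,3-dibromo-4,5-bis(tert-butyldimethylsilyloxy)benzyl]phenyl]ethyl acetate | CC(=O)OCCc1cc(O[Si](C)(C)C(C)(C)C)c(O[Si](C)(C)C(C)(C)C)c(Br)c1Cc1cc(O[Si](C)(C)C(C)(C)C)c(O[Si](C)(C)C(C)(C)C)c(Br)c1Br
F8 | step 6 | 2-[3-bromo-4,5-bis(tert-butyldimethylsilyloxy)-2-[2,3-dibromo-4,5-bis(tert-butyldimethylsilyloxy)benzyl]phenyl]ethanol | OCCc1cc(O[Si](C)(C)C(C)(C)C)c(O[Si](C)(C)C(C)(C)C)c(Br)c1Cc1cc(O[Si](C)(C)C(C)(C)C)c(O[Si](C)(C)C(C)(C)C)c(Br)c1Br
F9 | step 6 | pyridinium 2-[3-bromo-4,5-bis(tert-butyldimethylsilyloxy)-2-[2,3-dibromo-4,5-bis(tert-butyldimethylsilyloxy)benzyl]phenyl]ethyl sulfate | [O-]S(=O)(=O)OCCc1cc(O[Si](C)(C)C(C)(C)C)c(O[Si](C)(C)C(C)(C)C)c(Br)c1Cc1cc(O[Si](C)(C)C(C)(C)C)c(O[Si](C)(C)C(C)(C)C)c(Br)c1Br.c1cc[nH+]cc1
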